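The data are calculated from invented constants.

Just 2.3 percentage points of target went between 1.67 d and 2.50 d in the north-west flask, after 5.6 points in the equal step before. Hold on to that ratio of 0.411. You are asked about this same flask, charged with substrate, partner and precatalyst, where target is the one species followed.

common to all: substrate 0.10 M; partner 0.105 M; precatalyst 10 mM; temperature −20 °C
- north-west: the very flask that is asked about, followed so far
- flask: time 3.0 d

north-west run (percent of the substrate charged): time / d: target / % = 0.208: 21.2; 0.333: 24.9; 0.500: 25.9; 0.833: 22.8; 1.67: 17.2; 2.50: 14.9

(standard deviation of a reading: 0.5 percentage points)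

- red: at 3.0 d take out 90% of the target then present, then wait 40 h
- blue: change nothing and wait 40 h more
- amber: at 3.0 d add precatalyst, 100% of the amount charged, then wait 40 h
- green: at 3.0 d add partner, 50.0% of the amount charged, then wait 40 h
- teal: at 3.0 d raise the temperature by 20 K, then wait 40 h

- target, in percent of the substrate first charged, at 3.0 d
- the remedy with the largest gain of target, or "none" below 2 percentage points (red / blue / amber / green / teal / none)
- target present, with what was taken out counted in, in percent of the substrate first charged, after green
- target present, with what was taken out counted in, in percent of the substrate first charged, after teal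

- removed target is counted in
- the earlier runs do not show what temperature does; that part of a forecast is a guess
- additions bring no volume worth counting

Turn the question round: what would the readings show if target kept draining at a steady share? Each step would take the share lost in the step before, so the last drop would be 4.2 points. The reading falls 1.9 points short of that, with a scatter of 0.5 points per reading, so I take target to be levelling off.

If each drop stays 0.411 of the one before, the north-west flask levels at 13.3%. Call that the floor, the target level at which a flask stops falling. The peak is then kinetic control and the floor thermodynamic control.

My reckoning puts target at 14.2% at 3.0 d. If the floor is a balance, target taken out should refill, and I let it refill at the pace of the fall. The 40 h of waiting spans 2.01 steps, so red should count in at about 24.1%, a gain of 9.9 points over 14.2%, more than the 2 points bar. Best is therefore not none. I can't read from these readings what green and teal do, so I give them no figures.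

The forecast gives 14.2%, as my reckoning does, but parts from me on best with none, and has 13.4% after green and 13.1% after teal: “Green does nothing much”.

The flask gives 15.6%, and teal gains most at 23 points, ahead of red at 11 points and green at 4 points. Green ends at 19.5% and teal at 38.5%.

    substrate + partner ⇌ target (K = 9.30 M⁻¹, k = 0.910 M⁻¹ h⁻¹, Ea = 70.0 kJ mol⁻¹, ΔH = 13.0 kJ mol⁻¹)
    target + catalyst ⇌ isomer of the product + catalyst, rate k2*[catalyst]*[target] forward; the back reaction follows from the equilibrium constant (k = 4.00 M⁻¹ h⁻¹, Ea = 54.0 kJ mol⁻¹)
    substrate + partner ⇌ isomer of the product (K = 26.0 M⁻¹, k = 0.370 M⁻¹ h⁻¹, Ea = 61.0 kJ mol⁻¹, ΔH = −63.0 kJ mol⁻¹)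
    partner + precatalyst → catalyst + spent reagent (k = 0.540 M⁻¹ h⁻¹, Ea = 70.0 kJ mol⁻¹)
    (constants at −20 °C)

The first equation gives the floor a use elsewhere: divide it by what the flask holds at 30.0 d, 42.8% of substrate and 36.0% of partner, and [target]/([substrate][partner]) comes to 8.21 M⁻¹. The neighbour flask with 0.25 M of substrate holds 66.2% of substrate and 14.0% of partner at 3.00 d. That quotient gives it 8.01% of target, and the neighbour holds 9.21%.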